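Labels: ring B (seven-membered) runs C1 (ester carbinol), C2, C3 (methyl-bearing alkene carbon), C4, C5 (ketone), C6 (angular methyl), C10 (fusion CH). Ring A (five-membered) runs C6, C7, C8, C9 (isopropyl carbinol), C10. Alpha is the face of the C6 methyl, beta the other.
Retrosynthetic cuts, in order: the C1–O acyl bond, C3–CH3 together with the C3=C4 unsaturation, the C10–H/C1–O pair (back to a C1=C10 alkene), C9–isopropyl, then C9–C10, and last C6–C7 and C6–CH3.
What allows the C9–C10 cut: C6 is fully substituted and lies between the C5 carbonyl and C10. Raising C10 to a ketone therefore turns ring B into a mirror-symmetric 2,2-disubstituted cycloheptane-1,3-dione, whose C7–C8–C9 arm ends in an aldehyde within five-ring reach of either carbonyl.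
Forward order: ring B is bought as cycloheptane-1,3-dione, C6 is filled by methylation and addition to acrolein, and ring A closes by carbene-catalysed C9–C10 bond formation. All later steps decorate the bicycle (isopropyl, C1 oxygen, vanillate, C3-methyl enone).
Stereochemistry: the chiral carbene chooses between the two enantiotopic ketones and so fixes C6. C9 follows from attack opposite the angular methyl, C1 from epoxidation directed by the C9 hydroxyl, and C10 from hydrogen-atom delivery opposite the titanium-bound C1 oxygen.

Key step: step 3

Assumption: the sense of induction of the aminoindanol-derived triazolium salt on the seven-membered dione is taken to follow that on the smaller-ring diones; both antipodes of the precatalyst are sold, and the one that gives (6S,10R)-6 is meant.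

Step 1
Reactants: 1 cycloheptane-1,3-dione; 2 iodomethane
Product: 3 2-methylcycloheptane-1,3-dione
Conditions: MeI (1.05 equiv), K2CO3, acetone, reflux
Reagents that add atoms: iodomethane CI
Why: C-alkylation of the stabilised 1,3-dicarbonyl enolate (SN2 on MeI) is routine for cyclic 1,3-diones, near-stoichiometric MeI limits double methylation, and no stereocentre is formed.

Step 2
Reactants: 3 2-methylcycloheptane-1,3-dione; 4 acrolein
Product: 5 3-(1-methyl-2,7-dioxocycloheptyl)propanal
Conditions: acrolein (1.5 equiv), Et3N (10 mol %), MeCN, 0 °C to rt
Reagents that add atoms: acrolein C=CC=O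
Why: Amine-catalysed Michael addition of a 2-substituted 1,3-dione to acrolein builds quaternary C6, which stays prochiral because the two ring carbonyls are still equivalent.

Step 3
Reactants: 5 3-(1-methyl-2,7-dioxocycloheptyl)propanal
Product: 6 (6S,10R)-ketol (cis-fused bicyclo[5.3.0]decane; C9 ketone; C10 alpha-OH; C5 ketone; C6 alpha-methyl)
Conditions: aminoindanol-derived N-pentafluorophenyl triazolium tetrafluoroborate (15 mol %), Et3N (15 mol %), CH2Cl2, rt
Reagents that add atoms: none
Why: The free carbene adds to the C9 aldehyde and a proton shift turns C9 into an enaminol-type acyl anion equivalent (Breslow-type intermediate), which adds to one ring carbonyl (C10); collapse of the adduct expels the carbene and leaves a C9 ketone next to a tertiary C10 alcohol. This is the intramolecular crossed aldehyde–ketone benzoin reaction, known as a desymmetrisation of 2,2-disubstituted cyclopentane- and cyclohexane-1,3-diones that carry the same 3-oxopropyl arm. Ring A closes in a 5-exo-trig mode, C9 attacking the C10 carbonyl carbon while the carbonyl oxygen stays outside the new ring. C6 is set by the catalyst, whose indane wall should let only one of the two enantiotopic carbonyls reach the nucleophilic carbon, and C10 is set relative to C6 by the three-atom tether, which can bridge only on its own side of ring B, so that OH and CH3 end up cis. The step needs the aldehyde as donor and a ketone as acceptor, which is secured by the carbene adding only to the unhindered aldehyde and by intramolecularity; the competing bridged aldol of a ring enolate onto the aldehyde is held back by a weak amine base in substoichiometric amount.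

Step 4
Reactants: 6 (6S,10R)-ketol
Product: 8 (6S)-enedione (C1=C10 alkene conjugated to the C9 ketone; C5 ketone), via chlorosulfite 7 (not isolated)
Conditions: SOCl2, pyridine, 0 °C
Reagents that add atoms: none
Why: Chlorosulfite formation and pyridine-induced E2 loss is the classical dehydration of tertiary alpha-ketols, and of the three carbons around C10 only C1 bears hydrogen (C6 is fully substituted, C9 is the ketone carbon), so a single enone regioisomer should form and the transient C10 centre is erased on purpose.

Step 5
Reactants: 8 (6S)-enedione; 9 isopropylmagnesium chloride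
Product: 10 (6S,9R)-allylic alcohol (C9 alpha-OH and beta-isopropyl; C1=C10 alkene; C5 ketone)
Conditions: CeCl3 (anhydrous), i-PrMgCl (1.2 equiv), THF, −78 °C; H2O
Reagents that add atoms: isopropylmagnesium chloride CC(C)[Mg]Cl
Why: Organocerium 1,2-addition: the weakly basic, bulky reagent should add to the open s-cis C9 enone carbonyl (flanked by a CH2 and an sp2 carbon) much faster than to the C5 cycloheptanone shielded by quaternary C6, and it should approach ring A opposite the angular methyl, since the flat C5 carbonyl places no substituent over the beta face, giving beta-isopropyl and alpha-OH (9R).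

Step 6
Reactants: 10 (6S,9R)-allylic alcohol
Product: 11 (1R,6S,9R,10S)-epoxy alcohol (alpha C1–C10 epoxide cis to the C9 OH; C5 ketone)
Conditions: VO(acac)2 (5 mol %), t-BuOOH, toluene, 0 °C to rt
Reagents that add atoms: tert-butyl hydroperoxide CC(C)(C)OO
Why: Vanadium-catalysed directed epoxidation of an allylic alcohol: the C9 alkoxide binds the pentavalent vanadium peroxide and delivers oxygen to the alkene face it occupies (alpha, also the face not covered by C2–C5 of ring B), which sets C1 as R, while the C5 ketone is inert.

Step 7
Reactants: 11 (1R,6S,9R,10S)-epoxy alcohol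
Product: 12 (1R,6S,9R,10S)-diol ketone (trans-fused; C1 alpha-OH; H10 beta; C9 alpha-OH; C5 ketone)
Conditions: Cp2TiCl2 (2.5 equiv), Mn, THF, rt; then 11, t-BuSH (10 equiv), rt; H2O
Reagents that add atoms: none
Why: Cp2TiCl-mediated reductive epoxide opening, precedented for trisubstituted 2,3-epoxy alcohols giving 1,3-diols: trivalent titanium cleaves the C10–O bond to the tertiary C10 radical and keeps the C1–O bond, the thiol (whose thiyl radical is taken up by a second Cp2TiCl and returns as thiol on work-up) should transfer hydrogen on the beta face, away from the bulky C1 titanium alkoxide, the C9 oxygen and the angular methyl, to give the trans fusion (10S), and its high transfer rate is meant to outrun attack of the radical on the C5 carbonyl.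

Step 8
Reactants: 13 vanillic acid
Product: 15 4-(tert-butyldimethylsilyloxy)-3-methoxybenzoic acid, via bis-silyl vanillate 14 (not isolated)
Conditions: TBSCl (2.3 equiv), imidazole, DMF, rt; then AcOH–THF–H2O, rt
Reagents that add atoms: tert-butyldimethylsilyl chloride CC(C)(C)[Si](C)(C)Cl
Why: Exhaustive silylation followed by selective hydrolysis of the much more labile silyl ester is the usual access to O-silylated hydroxybenzoic acids.

Step 9
Reactants: 12 (1R,6S,9R,10S)-diol ketone; 15 4-(tert-butyldimethylsilyloxy)-3-methoxybenzoic acid
Product: 16 C1 O-TBS-vanillate of 12 (C9 OH free; C5 ketone)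
Conditions: DCC, DMAP (cat.), CH2Cl2, rt
Reagents that add atoms: 4-(tert-butyldimethylsilyloxy)-3-methoxybenzoic acid COc1cc(C(=O)O)ccc1O[Si](C)(C)C(C)(C)C
Why: Steglich esterification acylates the only secondary alcohol, the tertiary C9 OH being inert under DCC/DMAP, and C1 keeps its configuration because its C–O bond is not broken.

Step 10
Reactants: 16 C1 O-TBS-vanillate of 12
Product: 17 C3=C4 enone (C5 ketone now conjugated; otherwise as 16)
Conditions: IBX (2 equiv), DMSO–fluorobenzene, 70 °C
Reagents that add atoms: none
Why: IBX dehydrogenation of a ketone through its enol: C6 carries no hydrogen, so C5 can enolise only toward C4 and only the C3=C4 enone can form, and ester, aryl silyl ether and tertiary alcohol tolerate the reagent.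

Step 11
Reactants: 17 C3=C4 enone; 18 methyllithium
Product: 19 C3-methyl C4=C5 trimethylsilyl enol ether (C9 OTMS; C3 configuration not controlled)
Conditions: MeLi, CuI, Et2O, 0 °C; then TMSCl, 17, THF, −78 °C
Reagents that add atoms: methyllithium [Li]C; chlorotrimethylsilane C[Si](C)(C)Cl
Why: TMSCl-accelerated conjugate addition of lithium dimethylcuprate delivers methyl to C3 and traps the enolate regiospecifically as the enol silane while the C9 alkoxide is capped in the same operation; the aryl ester and aryl silyl ether tolerate Me2CuLi at −78 °C, and the new C3 centre is erased in the next step.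

Step 12
Reactants: 19 C3-methyl C4=C5 trimethylsilyl enol ether
Product: 20 bis-silylated target (C3-methyl C3=C4 enone; C9 OTMS; aryl OTBS)
Conditions: Pd(OAc)2 (1.1 equiv), MeCN, rt
Reagents that add atoms: none
Why: Saegusa–Ito oxidation: divalent palladium forms the oxa-allyl complex at C4 and beta-hydride loss from C3 restores the enone, now trisubstituted, under neutral conditions that spare the base-sensitive C1 acyloxy group.

Step 13
Reactants: 20 bis-silylated target
Product: 21 target (1R,6S,9R,10S)-vanillate
Conditions: HF·pyridine, THF, 0 °C to rt
Reagents that add atoms: none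
Why: Fluoride-driven cleavage of the aryl TBS and tertiary TMS ethers in a mildly acidic medium avoids base-induced vinylogous E1cB loss of vanillate from C1 and touches none of the four stereocentres.

Compound list
1 | cycloheptane-1,3-dione | O=C1CCCCC(=O)C1 | starting material
2 | iodomethane | CI | starting material
3 | 2-methylcycloheptane-1,3-dione | CC1C(=O)CCCCC1=O | intermediate
4 | acrolein | C=CC=O | starting material
5 | 3-(1-methyl-2,7-dioxocycloheptyl)propanal | CC1(CCC=O)C(=O)CCCCC1=O | intermediate
6 | (6S,10R)-ketol, cis-fused, C9 ketone, C10 alpha-OH, C5 ketone | O=C1CC[C@]2(C)C(=O)CCCC[C@]12O | intermediate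
7 | C10 chlorosulfite of 6 (not isolated) | O=C1CC[C@]2(C)C(=O)CCCC[C@]12OS(=O)Cl | intermediate
8 | (6S)-enedione, C1=C10–C9=O enone and C5 ketone | O=C1CCCC=C2[C@]1(C)CCC2=O | intermediate
9 | isopropylmagnesium chloride | CC(C)[Mg]Cl | starting material
10 | (6S,9R)-allylic alcohol | O=C1CCCC=C2[C@]1(C)CC[C@@]2(O)C(C)C | intermediate
11 | (1R,6S,9R,10S)-epoxy alcohol, alpha epoxide | O=C1CCC[C@H]2O[C@@]23[C@]1(C)CC[C@@]3(O)C(C)C | intermediate
12 | (1R,6S,9R,10S)-diol ketone, trans-fused | O[C@@H]1CCCC(=O)[C@@]2(C)CC[C@@](O)(C(C)C)[C@H]12 | intermediate
13 | vanillic acid | COc1cc(C(=O)O)ccc1O | starting material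
14 | tert-butyldimethylsilyl 4-(tert-butyldimethylsilyloxy)-3-methoxybenzoate (not isolated) | COc1cc(C(=O)O[Si](C)(C)C(C)(C)C)ccc1O[Si](C)(C)C(C)(C)C | intermediate
15 | 4-(tert-butyldimethylsilyloxy)-3-methoxybenzoic acid | COc1cc(C(=O)O)ccc1O[Si](C)(C)C(C)(C)C | intermediate
16 | C1 O-TBS-vanillate of 12 | COc1cc(C(=O)O[C@@H]2CCCC(=O)[C@@]3(C)CC[C@@](O)(C(C)C)[C@H]23)ccc1O[Si](C)(C)C(C)(C)C | intermediate
17 | C3=C4 enone | COc1cc(C(=O)O[C@@H]2CC=CC(=O)[C@@]3(C)CC[C@@](O)(C(C)C)[C@H]23)ccc1O[Si](C)(C)C(C)(C)C | intermediate
18 | methyllithium | [Li]C | starting material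
19 | C3-methyl C4=C5 trimethylsilyl enol ether, C9 OTMS, C3 epimers | COc1cc(C(=O)O[C@@H]2CC(C)C=C(O[Si](C)(C)C)[C@@]3(C)CC[C@@](O[Si](C)(C)C)(C(C)C)[C@H]23)ccc1O[Si](C)(C)C(C)(C)C | intermediate
20 | bis-silylated target | COc1cc(C(=O)O[C@@H]2CC(C)=CC(=O)[C@@]3(C)CC[C@@](O[Si](C)(C)C)(C(C)C)[C@H]23)ccc1O[Si](C)(C)C(C)(C)C | intermediate
21 | target vanillate (1R,6S,9R,10S in the labels used here) | COc1cc(C(=O)O[C@@H]2CC(C)=CC(=O)[C@@]3(C)CC[C@@](O)(C(C)C)[C@H]23)ccc1O | target

Total steps: 13. Longest linear sequence: 12 (steps 1–7 and 9–13).

Steps most likely to fail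

Step 7.
- **What may go wrong:** the tertiary C10 radical may add to the neighbouring C5 carbonyl (3-exo closure, then acyl migration or trapping as a cyclopropanol) before it is quenched. Hydrogen transfer may also be poorly face-selective.
- **Fallback (from 11, back at 17):** the carbonyl is taken out of play before the radical is made.
  - NaBH4 in MeOH reduces the C5 ketone of 11 to the epoxy diol F1 (either C5 epimer serves).
  - TESCl and imidazole cap the secondary alcohol to give the C5 triethylsilyl ether F2.
  - Opening with Cp2TiCl and 1,4-cyclohexadiene gives the C1,C9-diol silyl ether F3.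
  - Steglich coupling with 15 gives the silylated ester F4.
  - PPTS in MeOH removes the alkyl TES group beside the aryl TBS ether to give the C5 alcohol ester F5.
  - An excess of IBX at 70 °C carries the alcohol through the ketone stage to enone 17 in one operation.

Step 5.
- **What may go wrong:** addition to the C5 carbonyl may compete, and facial selectivity at C9 may be poor because ring B is flexible.
- **Fallback (from 8, back at 12):** the C1 oxygen is installed first and the isopropyl group last.
  - Weitz–Scheffer epoxidation of 8 (t-BuOOH, DBU) should attack C1 from the alpha face, since C2–C5 of ring B lie on the beta side of the enone plane. This gives the epoxy diketone F6.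
  - The selenoborate made from (PhSe)2 and NaBH4 in EtOH with AcOH opens alpha,beta-epoxy ketones at the alpha carbon only. It gives the hydroxy diketone F7, whose C10 centre can equilibrate to the trans fusion.
  - Isopropylcerium dichloride (from 9 and CeCl3, excess, −78 °C) should then add to the C9 cyclopentanone, which is activated by chelation to the C1 alkoxide. Attack should come from the beta face, which carries only H10, and deliver 12 directly.

Step 3.
- **What may go wrong:** bridged aldol closure of a ring enolate onto the aldehyde, slow addition to the less electrophilic seven-membered ketone, and weak discrimination between the enantiotopic carbonyls of a flexible ring.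
- **Fallback (from 5, back at 6):** the same C9–C10 bond is closed reductively and the product is resolved.
  - SmI2 (THF, t-BuOH, −78 °C) couples the aldehyde ketyl with one ring ketone to give the racemic cis-fused cis-C9,C10-diol F8.
  - Acylative kinetic resolution with Candida antarctica lipase B and vinyl acetate should leave the (9S)-diol F9 and turn its antipode into the antipodal acetate F10, which is separated.
  - Parikh–Doering oxidation (SO3·pyridine, DMSO, Et3N) of the secondary alcohol of F9 gives 6.

Further compounds
F1 | step 7 | epoxy diol (C5 carbinol, C5 epimers) | OC1CCC[C@H]2O[C@@]23[C@]1(C)CC[C@@]3(O)C(C)C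
F2 | step 7 | C5 triethylsilyl ether of F1 | CC[Si](CC)(CC)OC1CCC[C@H]2O[C@@]23[C@]1(C)CC[C@@]3(O)C(C)C
F3 | step 7 | C1,C9-diol silyl ether (trans-fused, C5 OTES) | O[C@@H]1CCCC(O[Si](CC)(CC)CC)[C@@]2(C)CC[C@@](O)(C(C)C)[C@H]12
F4 | step 7 | silylated ester (C1 O-TBS-vanillate, C5 OTES) | COc1cc(C(=O)O[C@@H]2CCCC(O[Si](CC)(CC)CC)[C@@]3(C)CC[C@@](O)(C(C)C)[C@H]23)ccc1O[Si](C)(C)C(C)(C)C
F5 | step 7 | C5 alcohol ester | COc1cc(C(=O)O[C@@H]2CCCC(O)[C@@]3(C)CC[C@@](O)(C(C)C)[C@H]23)ccc1O[Si](C)(C)C(C)(C)C
F6 | step 5 | epoxy diketone (alpha C1–C10 epoxide) | O=C1CCC[C@H]2O[C@@]23[C@]1(C)CCC3=O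
F7 | step 5 | hydroxy diketone (C1 alpha-OH, H10 beta) | O[C@@H]1CCCC(=O)[C@@]2(C)CCC(=O)[C@H]12
F8 | step 3 | racemic cis-fused cis-C9,C10-diol | O[C@H]1CC[C@]2(C)C(=O)CCCC[C@]12O.O[C@@H]1CC[C@@]2(C)C(=O)CCCC[C@@]12O
F9 | step 3 | (9S)-diol, single enantiomer | O[C@H]1CC[C@]2(C)C(=O)CCCC[C@]12O
F10 | step 3 | antipodal acetate | CC(=O)O[C@@H]1CC[C@@]2(C)C(=O)CCCC[C@@]12O
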